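The bicycle is cut at C4–C5 and C8–C8a (azulene numbering). The cut exploits that, in the seven-membered ring, C4 carries only one exocyclic carbon and adjoins fusion atom C3a, while C5–C8 is a plain four-carbon chain ending at carbinol C8. C4, C3a and C8a therefore come from a cyclopentenyl diazoacetate, C5–C8 from a 1-silyloxy-2-alkylbutadiene. One rhodium-catalysed operation, cyclopropanation followed by a Cope shift, couples the fragments, closes the seven-membered ring and sets C8 and C8a. The diazo ester holds C1/C2 as a cis-diol acetonide, later the leaving group for the C2–C3 alkene; its ester becomes the exocyclic methylene.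

Key step: step 15

Conventions: the azulene numbering of the target is used for all bicyclic compounds and for the fragment atoms that end up there. The side chain is C1′ (methine), C2′ (methylene), C3′ (carbinol). β is the face that bears H-3a, H-7, H-8, H-8a and the C1 hydroxyl in the target; α is the opposite face (C1 methyl, C8 oxygen, C7 side chain).

Assumption: the sense of induction of the prolinate catalyst follows the empirical model for donor/acceptor carbenoids (S catalyst, styrene and methyl phenyldiazoacetate give the (1R,2S)-cyclopropane); mapped onto 10 + 20 this calls for the S catalyst, and both antipodes are commercial.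

Step 1
Reactants: 1 2-methylcyclopent-2-en-1-one
Product: 2 (S)-2-methylcyclopent-2-en-1-ol
Conditions: (R)-Me-CBS (10 mol %), BH3·SMe2, THF, −20 °C; MeOH
Reagents that add atoms: none
Why: Corey–Bakshi–Shibata reduction in which the alkenyl side of the enone acts as the large group, so the R catalyst should give the S carbinol, a relay centre for C1/C2 whose residual antipode is purged as a diastereomer after coupling with 20.

Step 2
Reactants: 2 (S)-2-methylcyclopent-2-en-1-ol
Product: 3 (1S,3S)-2-methylcyclopentane-1,2,3-triol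
Conditions: OsO4 (1 mol %), NMO, acetone–H2O, 0 → 23 °C
Reagents that add atoms: N-methylmorpholine N-oxide C[N+]1([O-])CCOCC1; water O
Why: Upjohn dihydroxylation, a syn addition that by the empirical anti rule for allylic alcohols should occur on the ring face opposite to the hydroxyl and so creates the C1/C2 cis-diol in one absolute sense.

Step 3
Reactants: 3 (1S,3S)-2-methylcyclopentane-1,2,3-triol
Product: 4 (3aR,4S,6aS)-2,2,3a-trimethyltetrahydro-4H-cyclopenta[d][1,3]dioxol-4-ol (free hydroxyl trans to the dioxolane)
Conditions: Me2C(OMe)2, p-TsOH (2 mol %), acetone, 23 °C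
Reagents that add atoms: 2,2-dimethoxypropane COC(C)(C)OC
Why: Acid-catalysed transketalisation bridges only the cis-vicinal C1/C2 hydroxyls of a cyclopentane, and the isomeric acetonide from any meso all-cis triol is removed here by chromatography so that it cannot lower the enantiomeric purity.

Step 4
Reactants: 4 acetonide alcohol
Product: 5 (3aS,6aS)-2,2,3a-trimethyltetrahydro-4H-cyclopenta[d][1,3]dioxol-4-one
Conditions: Dess–Martin periodinane, CH2Cl2, 23 °C
Reagents that add atoms: none
Why: Dess–Martin oxidation removes the relay centre and gives a ketone (carbonyl = future C8a) that can enolise only towards C3a because C1 is quaternary.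

Step 5
Reactants: 5 acetonide ketone; 6 methyl bromoacetate
Product: 7 methyl 2-[(3aS,5R,6aS)-2,2,3a-trimethyl-4-oxotetrahydro-4H-cyclopenta[d][1,3]dioxol-5-yl]acetate (acetate arm trans to the dioxolane)
Conditions: LiN(iPr)2, THF, −78 °C; 6, DMPU, −78 → −30 °C
Reagents that add atoms: none
Why: Lithium enolate alkylation with a reactive α-bromo ester attaches C4 and the ester carbon to C3a from the convex face, and the new centre is erased in step 6.

Step 6
Reactants: 7 keto ester
Product: 8 methyl 2-[(3aS,6aS)-2,2,3a-trimethyl-4-(trifluoromethylsulfonyloxy)-6,6a-dihydro-3aH-cyclopenta[d][1,3]dioxol-5-yl]acetate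
Conditions: KN(SiMe3)2, THF, −78 → −40 °C; PhNTf2, −78 → 0 °C
Reagents that add atoms: N-phenylbis(trifluoromethanesulfonimide) O=S(=O)(N(c1ccccc1)S(=O)(=O)C(F)(F)F)C(F)(F)F
Why: Enol triflate formation, in which the ketone is much more acidic than the ester and has H-3a as its only α-hydrogen, so equilibrating deprotonation and O-sulfonylation fix the double bond at C3a=C8a.

Step 7
Reactants: 8 vinyl triflate
Product: 9 methyl 2-[(3aR,6aS)-2,2,3a-trimethyl-6,6a-dihydro-3aH-cyclopenta[d][1,3]dioxol-5-yl]acetate
Conditions: Pd(OAc)2 (5 mol %), PPh3 (10 mol %), HCO2H, Et3N, DMF, 60 °C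
Reagents that add atoms: none
Why: Palladium-catalysed formate reduction of a vinyl triflate replaces OTf by H without moving the β,γ-double bond, and the ketal oxygen at C1 is too poor a leaving group for zerovalent palladium.

Step 8
Reactants: 9 cyclopentenylacetate
Product: 10 methyl 2-diazo-2-[(3aR,6aS)-2,2,3a-trimethyl-6,6a-dihydro-3aH-cyclopenta[d][1,3]dioxol-5-yl]acetate
Conditions: p-ABSA, DBU, MeCN, 0 °C
Reagents that add atoms: 4-acetamidobenzenesulfonyl azide CC(=O)Nc1ccc(cc1)S(=O)(=O)N=[N+]=[N-]
Why: Regitz diazo transfer to the allylic ester methylene is the standard access to vinyldiazoacetates, and low temperature with excess azide favours trapping of the small dienolate concentration over loss of the C1 alkoxide.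

Step 9
Reactants: 11 methyl (R)-3-methylglutarate
Product: 12 methyl (3R)-5-hydroxy-3-methylpentanoate
Conditions: BH3·SMe2, THF, 0 → 23 °C; MeOH
Reagents that add atoms: none
Why: Chemoselective borane reduction of a carboxylic acid beside a methyl ester differentiates the two arms of the glutarate without touching the stereocentre (future C1′).

Step 10
Reactants: 12 hydroxy ester
Product: 13 methyl (3R)-5-(tert-butyldiphenylsilyloxy)-3-methylpentanoate
Conditions: TBDPSCl, imidazole, CH2Cl2, 23 °C
Reagents that add atoms: tert-butylchlorodiphenylsilane CC(C)(C)[Si](Cl)(c1ccccc1)c1ccccc1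
Why: Standard silylation gives an ether that resists base, hydride and the carbenoid and can later be cleaved beside the hindered C8 TBS ether.

Step 11
Reactants: 13 silyloxy ester
Product: 14 (3R)-5-(tert-butyldiphenylsilyloxy)-3-methylpentanal
Conditions: iBu2AlH (1.05 equiv), CH2Cl2, −78 °C
Reagents that add atoms: none
Why: Low-temperature half-reduction of the ester stops at the stable aluminium hemiacetal, which releases the aldehyde on work-up.

Step 12
Reactants: 14 aldehyde
Product: 15 (E)-N-cyclohexyl aldimine of 14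
Conditions: c-C6H11NH2, MgSO4, Et2O, 0 → 23 °C
Reagents that add atoms: cyclohexylamine NC1CCCCC1
Why: Imine condensation blocks self-aldolisation and defines this aldehyde as the nucleophile of the crossed aldol.

Step 13
Reactants: 15 aldimine; 16 acetaldehyde
Product: 19 (2E)-2-[(2R)-4-(tert-butyldiphenylsilyloxy)butan-2-yl]but-2-enal, via hydroxy imine 17 (not isolated), via aldol 18 (not isolated)
Conditions: LiN(iPr)2, THF, 0 °C; 16, −78 °C; aq. oxalic acid, THF, 23 °C
Reagents that add atoms: water O
Why: Wittig directed aldol condensation, in which the lithiated aldimine (C7) adds to acetaldehyde (C6/C5) and acidic hydrolysis releases the aldol, which dehydrates to the more stable E enal.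

Step 14
Reactants: 19 enal
Product: 20 1-(tert-butyldimethylsilyloxy)-2-[(2R)-4-(tert-butyldiphenylsilyloxy)butan-2-yl]buta-1,3-diene, OTBS trans to the vinyl group (Z by the sequence rule)
Conditions: TBSOTf, Et3N, Et2O, 0 → 23 °C
Reagents that add atoms: tert-butyldimethylsilyl triflate CC(C)(C)[Si](C)(C)OS(=O)(=O)C(F)(F)F
Why: Soft γ-deprotonation and O-silylation of the s-trans enal, as established for tiglic aldehyde, should give the dienol ether with oxygen trans to the vinyl group.

Step 15
Reactants: 10 cyclopentenyl diazoacetate; 20 silyloxydiene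
Product: 22 hydroazulene 1,4-diene ester (C3a=C4 enoate; C6=C7 alkene bearing the side chain; 8α-OTBS; H-8 and H-8a both β; 1,2-acetonide β), via cis-divinylcyclopropane 21 (not isolated)
Conditions: Rh2(S-DOSP)4 (1 mol %), hexanes, −20 → 23 °C, 10 added over 3 h to 20 (1.3 equiv); then 40 °C
Reagents that add atoms: none
Why: Loss of N2 from 10 at the divalent rhodium centre gives a donor/acceptor vinylcarbenoid that adds to the terminal C5=C6 vinyl group of 20 with the cyclopentenyl donor cis to the silyloxyvinyl arm (cyclopropane 21). This cis-divinylcyclopropane undergoes a [3,3] shift through the obligatory boat transition state, which breaks C4–C6 and makes C8–C8a, so the seven-membered ring closes by sigmatropic expansion of the three-membered ring onto the existing cyclopentene; the closest known reaction type is the tandem cyclopropanation/Cope rearrangement (formal (4+3) cycloaddition) of vinyldiazoacetates with dienes. The OTBS group on C8 and C1 on C8a are both trans to the cyclopropane and point out of the boat, so H-8 and H-8a should end up cis, and their absolute sense is relayed from C4/C6 of 21, that is from the carbenoid face selected by the prolinate ligands. With the S catalyst the new C8–C8a bond should form on the α face of the cyclopentene, the convex face of the dioxolane-fused bicycle, so catalyst and substrate are matched. Site selectivity for C5=C6 over the trisubstituted enol ether C7=C8 rests on the steric demand of donor/acceptor carbenoids, attack at the vinylogous position C8a is hindered by the quaternary neighbour C1, and a hydrocarbon solvent with slow addition suppresses carbene dimerisation.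

Step 16
Reactants: 22 hydroazulene 1,4-diene ester
Product: 23 6,7-dihydro ester (H-7 β, side chain 7α, C3a=C4 enoate intact)
Conditions: H2 (4 bar), PtO2 (10 mol %), EtOAc, 23 °C
Reagents that add atoms: none
Why: In this catalytic syn-hydrogenation the trisubstituted C6=C7 bond reacts before the tetrasubstituted enoate, and because the ring fusion locks the cycloheptadiene boat with only H-8 and H-8a on the exposed β face while the α face is folded over the other alkene, hydrogen should add from β and set H-7 cis to H-8.

Step 17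
Reactants: 23 6,7-dihydro ester
Product: 25 1β-hydroxy dienoate (C2=C3 and C3a=C4 conjugated with the ester, C1 carbinol free), via hemiketal 24 (not isolated)
Conditions: LiN(iPr)2 (1.5 equiv), THF, −78 → −20 °C; AcOH, −78 °C
Reagents that add atoms: none
Why: In this vinylogous E1cB (1,4-) elimination the amide base removes a C3 proton, the γ-site that is cis to the ester and far more accessible than the tertiary H-8a, the dienolate expels the C2 oxygen, and the hemiketal alkoxide then loses acetone and leaves the C1 configuration untouched.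

Step 18
Reactants: 25 hydroxy dienoate
Product: 26 dienyl diol (C4–CH2OH, 1β-OH)
Conditions: iBu2AlH (4 equiv), CH2Cl2, −78 → −20 °C
Reagents that add atoms: none
Why: iBu2AlH reduces the dienoate in 1,2-fashion to the primary dienylic alcohol while the tertiary alkoxide is a spectator.

Step 19
Reactants: 26 dienyl diol
Product: 29 4-methylene hydroazulene (H-3a β, cis-fused; C2=C3; 1β-OH; 8α-OTBS; primary OTBDPS), via sulfonylhydrazone adduct 27 (not isolated), via allylic diazene 28 (not isolated)
Conditions: IPNBSH, PPh3, DEAD, THF, 0 → 23 °C; CF3CH2OH–H2O, 23 °C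
Reagents that add atoms: none
Why: In the Myers reductive allylic transposition, Mitsunobu displacement occurs only at the primary carbinol, hydrolysis and loss of sulfinate give the monoalkyl diazene, and its retro-ene loss of N2 moves the double bond to C4=CH2 and should deliver H to C3a on the β face, because the α face is covered by C8 with its silyl ether and by the C1 methyl group.

Step 20
Reactants: 29 4-methylene hydroazulene
Product: 30 primary alcohol (C3′–OH free, 8α-OTBS kept)
Conditions: Bu4NF–AcOH (1:1), THF, 23 °C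
Reagents that add atoms: none
Why: Buffered fluoride desilylation cleaves the unhindered primary TBDPS ether faster than the secondary TBS ether flanked by C7 and C8a.

Step 21
Reactants: 30 primary alcohol
Product: 31 C3′ aldehyde
Conditions: Dess–Martin periodinane, pyridine, CH2Cl2, 0 °C
Reagents that add atoms: none
Why: Dess–Martin oxidation under pyridine buffer leaves the tertiary allylic alcohol, the skipped diene and the silyl ether untouched.

Step 22
Reactants: 31 C3′ aldehyde; 32 2-methylprop-1-enylmagnesium bromide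
Product: 33 C3′ allylic alcohols (both C3′ epimers)
Conditions: Me2C=CHMgBr (2.5 equiv), THF, −78 °C; aq. NH4Cl
Reagents that add atoms: none
Why: Grignard 1,2-addition (one equivalent is spent on the free hydroxyl) completes the carbon skeleton, and since the remote C1′ methyl centre gives no useful induction both epimers are carried on together.

Step 23
Reactants: 33 C3′ allylic alcohols
Product: 34 C3′ isobutenyl ketone
Conditions: Dess–Martin periodinane, pyridine, CH2Cl2, 0 °C
Reagents that add atoms: none
Why: Dess–Martin oxidation converges both epimers on a single enone.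

Step 24
Reactants: 34 C3′ isobutenyl ketone
Product: 35 (3′R)-allylic alcohol
Conditions: (S)-Me-CBS (30 mol %), catecholborane (3 equiv), toluene, −78 °C
Reagents that add atoms: none
Why: In this Corey–Bakshi–Shibata reduction catecholborane does not hydroborate the alkenes at −78 °C and the isobutenyl group acts as the large substituent, so the S catalyst should give the R carbinol by reagent control.

Step 25
Reactants: 35 (3′R)-allylic alcohol
Product: 36 (3′R)-acetate with 8α-OTBS
Conditions: Ac2O, pyridine, DMAP (5 mol %), CH2Cl2, 0 °C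
Reagents that add atoms: acetic anhydride CC(=O)OC(C)=O
Why: Acylation takes place at the unhindered secondary allylic alcohol, whereas the tertiary C1 hydroxyl does not react at 0 °C and C8 is still silylated.

Step 26
Reactants: 36 (3′R)-acetate with 8α-OTBS
Product: 37 CNP0209568.2
Conditions: Bu4NF, AcOH, THF, 23 → 40 °C
Reagents that add atoms: none
Why: Fluoride desilylation under acetic acid buffer is mild enough for the acetate, the tertiary allylic alcohol and the doubly allylic H-3a.

Compound list
1 | 2-methylcyclopent-2-en-1-one | CC1=CCCC1=O | starting material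
2 | (S)-2-methylcyclopent-2-en-1-ol | O[C@H]1CCC=C1C | intermediate
3 | (1S,3S)-2-methylcyclopentane-1,2,3-triol | O[C@H]1CC[C@H](O)C1(C)O | intermediate
4 | (3aR,4S,6aS)-2,2,3a-trimethyltetrahydro-4H-cyclopenta[d][1,3]dioxol-4-ol | O[C@H]1CC[C@@H]2OC(C)(C)O[C@]12C | intermediate
5 | (3aS,6aS)-2,2,3a-trimethyltetrahydro-4H-cyclopenta[d][1,3]dioxol-4-one | O=C1CC[C@@H]2OC(C)(C)O[C@]12C | intermediate
6 | methyl bromoacetate | COC(=O)CBr | starting material
7 | keto ester, acetate arm trans to the dioxolane | COC(=O)C[C@H]1C[C@@H]2OC(C)(C)O[C@]2(C)C1=O | intermediate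
8 | vinyl triflate | COC(=O)CC1=C(OS(=O)(=O)C(F)(F)F)[C@@]2(C)OC(C)(C)O[C@H]2C1 | intermediate
9 | cyclopentenylacetate (cis-diol acetonide) | COC(=O)CC1=C[C@@]2(C)OC(C)(C)O[C@H]2C1 | intermediate
10 | cyclopentenyl diazoacetate (cis-diol acetonide) | COC(=O)C(=[N+]=[N-])C1=C[C@@]2(C)OC(C)(C)O[C@H]2C1 | intermediate
11 | methyl (R)-3-methylglutarate | COC(=O)C[C@H](C)CC(=O)O | starting material
12 | methyl (3R)-5-hydroxy-3-methylpentanoate | COC(=O)C[C@H](C)CCO | intermediate
13 | methyl (3R)-5-(tert-butyldiphenylsilyloxy)-3-methylpentanoate | COC(=O)C[C@H](C)CCO[Si](c1ccccc1)(c1ccccc1)C(C)(C)C | intermediate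
14 | (3R)-5-(tert-butyldiphenylsilyloxy)-3-methylpentanal | O=CC[C@H](C)CCO[Si](c1ccccc1)(c1ccccc1)C(C)(C)C | intermediate
15 | (E)-N-cyclohexyl aldimine of 14 | C1CCCCC1/N=C/C[C@H](C)CCO[Si](c1ccccc1)(c1ccccc1)C(C)(C)C | intermediate
16 | acetaldehyde | CC=O | starting material
17 | β-hydroxy aldimine (mixture at the two new centres) | CC(O)C(/C=N/C1CCCCC1)[C@H](C)CCO[Si](c1ccccc1)(c1ccccc1)C(C)(C)C | intermediate
18 | aldol, 2-(1-hydroxyethyl) aldehyde (mixture at the two new centres) | CC(O)C(C=O)[C@H](C)CCO[Si](c1ccccc1)(c1ccccc1)C(C)(C)C | intermediate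
19 | (2E)-2-[(2R)-4-(tert-butyldiphenylsilyloxy)butan-2-yl]but-2-enal | C/C=C(/C=O)[C@H](C)CCO[Si](c1ccccc1)(c1ccccc1)C(C)(C)C | intermediate
20 | 1-silyloxy-2-alkylbuta-1,3-diene, OTBS trans to vinyl | C=C/C(=C/O[Si](C)(C)C(C)(C)C)[C@H](C)CCO[Si](c1ccccc1)(c1ccccc1)C(C)(C)C | intermediate
21 | cis-divinylcyclopropane (C4 R, C6 S; cyclopentenyl and silyloxyvinyl cis) | COC(=O)[C@]1(C2=C[C@@]3(C)OC(C)(C)O[C@H]3C2)C[C@H]1/C(=C/O[Si](C)(C)C(C)(C)C)[C@H](C)CCO[Si](c1ccccc1)(c1ccccc1)C(C)(C)C | intermediate
22 | hydroazulene 1,4-diene ester with C8 silyl ether | COC(=O)C1=C2C[C@@H]3OC(C)(C)O[C@]3(C)[C@H]2[C@@H](O[Si](C)(C)C(C)(C)C)C([C@H](C)CCO[Si](c4ccccc4)(c4ccccc4)C(C)(C)C)=CC1 | intermediate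
23 | 6,7-dihydro ester (H-7 β) | COC(=O)C1=C2C[C@@H]3OC(C)(C)O[C@]3(C)[C@H]2[C@@H](O[Si](C)(C)C(C)(C)C)[C@@H]([C@H](C)CCO[Si](c4ccccc4)(c4ccccc4)C(C)(C)C)CC1 | intermediate
24 | C1 hemiketal of the dienoate | COC(=O)C1=C2C=C[C@](C)(OC(C)(C)O)[C@H]2[C@@H](O[Si](C)(C)C(C)(C)C)[C@@H]([C@H](C)CCO[Si](c3ccccc3)(c3ccccc3)C(C)(C)C)CC1 | intermediate
25 | 1β-hydroxy dienoate | COC(=O)C1=C2C=C[C@](C)(O)[C@H]2[C@@H](O[Si](C)(C)C(C)(C)C)[C@@H]([C@H](C)CCO[Si](c3ccccc3)(c3ccccc3)C(C)(C)C)CC1 | intermediate
26 | dienyl diol | OCC1=C2C=C[C@](C)(O)[C@H]2[C@@H](O[Si](C)(C)C(C)(C)C)[C@@H]([C@H](C)CCO[Si](c3ccccc3)(c3ccccc3)C(C)(C)C)CC1 | intermediate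
27 | N-alkyl-N-(2-nitrophenylsulfonyl) acetone hydrazone | CC(C)=NN(CC1=C2C=C[C@](C)(O)[C@H]2[C@@H](O[Si](C)(C)C(C)(C)C)[C@@H]([C@H](C)CCO[Si](c3ccccc3)(c3ccccc3)C(C)(C)C)CC1)S(=O)(=O)c1ccccc1[N+](=O)[O-] | intermediate
28 | allylic monoalkyl diazene | N=NCC1=C2C=C[C@](C)(O)[C@H]2[C@@H](O[Si](C)(C)C(C)(C)C)[C@@H]([C@H](C)CCO[Si](c3ccccc3)(c3ccccc3)C(C)(C)C)CC1 | intermediate
29 | 4-methylene hydroazulene, H-3a β | C=C1CC[C@H]([C@H](C)CCO[Si](c3ccccc3)(c3ccccc3)C(C)(C)C)[C@H](O[Si](C)(C)C(C)(C)C)[C@H]2[C@@H]1C=C[C@]2(C)O | intermediate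
30 | primary alcohol | C=C1CC[C@H]([C@H](C)CCO)[C@H](O[Si](C)(C)C(C)(C)C)[C@H]2[C@@H]1C=C[C@]2(C)O | intermediate
31 | C3′ aldehyde | C=C1CC[C@H]([C@H](C)CC=O)[C@H](O[Si](C)(C)C(C)(C)C)[C@H]2[C@@H]1C=C[C@]2(C)O | intermediate
32 | 2-methylprop-1-enylmagnesium bromide | CC(C)=C[Mg]Br | starting material
33 | C3′ allylic alcohols, both epimers | C=C1CC[C@H]([C@H](C)CC(O)C=C(C)C)[C@H](O[Si](C)(C)C(C)(C)C)[C@H]2[C@@H]1C=C[C@]2(C)O | intermediate
34 | C3′ isobutenyl ketone | C=C1CC[C@H]([C@H](C)CC(=O)C=C(C)C)[C@H](O[Si](C)(C)C(C)(C)C)[C@H]2[C@@H]1C=C[C@]2(C)O | intermediate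
35 | (3′R)-allylic alcohol | C=C1CC[C@H]([C@H](C)C[C@H](C=C(C)C)O)[C@H](O[Si](C)(C)C(C)(C)C)[C@H]2[C@@H]1C=C[C@]2(C)O | intermediate
36 | (3′R)-acetate, 8α-OTBS | C=C1CC[C@H]([C@H](C)C[C@H](C=C(C)C)OC(C)=O)[C@H](O[Si](C)(C)C(C)(C)C)[C@H]2[C@@H]1C=C[C@]2(C)O | intermediate
37 | CNP0209568.2 | C=C1CC[C@H]([C@H](C)C[C@H](C=C(C)C)OC(C)=O)[C@H](O)[C@H]2[C@@H]1C=C[C@]2(C)O | target

Total step count: 26. Longest linear sequence: 20 (steps 1–8, 15–26).

Steps most likely to fail

Step 15. What may go wrong:
- incomplete control over which carbenoid face is attacked, which would erode C8/C8a relative to C1;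
- carbene dimerisation;
- closure of the diazo compound to a pyrazole before it meets the catalyst.

The fallback moves the stereocontrol from the catalyst to a covalently bound auxiliary. It sets out from 9. Saponification (LiOH, THF–H2O) should give the cyclopentenylacetic acid F1, and DCC/DMAP coupling with (S)-pantolactone (its antipode is available if the sense proves opposite) the pantolactonyl ester F2. Diazo transfer as in step 8 then gives the pantolactonyl diazoacetate F3. Decomposition with achiral Rh2(O2CC7H15)4 in the presence of 20 relies on the lactone carbonyl shielding one carbenoid face and should give the pantolactonyl cycloadduct F4. Hydrolysis with LiOH gives the cycloadduct acid F5, and methylation with Me3SiCHN2 comes back to the route at 22.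

Step 17. What may go wrong:
- deprotonation at H-8a instead of C3, followed by loss of the C8 silyloxy or the C1 oxygen;
- incomplete expulsion of the ketal oxygen, so that the quench merely deconjugates the ester.

The fallback separates alkene formation from the ester chemistry and sets out from 23. Reduction with iBu2AlH gives the acetonide allylic alcohol F6, and the transposition of step 19 (IPNBSH, PPh3, DEAD; CF3CH2OH–H2O) the 4-methylene acetonide F7. Aqueous acetic acid then frees the 1,2-diol F8, and Dess–Martin oxidation of its only oxidisable hydroxyl gives the 1-hydroxy-2-ketone F9. Condensation with 2,4,6-triisopropylbenzenesulfonyl hydrazide gives the trisylhydrazone F10. A Shapiro reaction (n-BuLi, 3.5 equiv, THF, −78 → 0 °C), which can deprotonate only at C3, installs C2=C3 and comes back to the route at 29.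

Step 19. What may go wrong:
- poor facial selectivity in the hydrogen transfer to C3a;
- ionisation of the activated dienylic alcohol before the sulfonylhydrazone displaces it.

The fallback replaces the sigmatropic hydrogen transfer by metal-bound hydride delivery and sets out from 26. Selective acylation of the primary hydroxyl (ClCO2Me, pyridine, 0 °C) gives the allylic methyl carbonate F11. Palladium-catalysed formate hydrogenolysis follows (Pd(OAc)2, PBu3, HCO2H–Et3N, THF). Zerovalent palladium should ionise the carbonate on the less hindered β face and pass hydride from bound formate to the more substituted allyl terminus C3a, which comes back to the route at 29.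

Further compounds
F1 | step 15 | cyclopentenylacetic acid (cis-diol acetonide) | OC(=O)CC1=C[C@@]2(C)OC(C)(C)O[C@H]2C1
F2 | step 15 | (S)-pantolactonyl cyclopentenylacetate | CC1(C)COC(=O)[C@H]1OC(=O)CC1=C[C@@]2(C)OC(C)(C)O[C@H]2C1
F3 | step 15 | (S)-pantolactonyl cyclopentenyl diazoacetate | CC1(C)COC(=O)[C@H]1OC(=O)C(=[N+]=[N-])C1=C[C@@]2(C)OC(C)(C)O[C@H]2C1
F4 | step 15 | (S)-pantolactonyl ester of the hydroazulene 1,4-diene | CC1(C)COC(=O)[C@H]1OC(=O)C1=C2C[C@@H]3OC(C)(C)O[C@]3(C)[C@H]2[C@@H](O[Si](C)(C)C(C)(C)C)C([C@H](C)CCO[Si](c4ccccc4)(c4ccccc4)C(C)(C)C)=CC1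
F5 | step 15 | hydroazulene 1,4-diene carboxylic acid | OC(=O)C1=C2C[C@@H]3OC(C)(C)O[C@]3(C)[C@H]2[C@@H](O[Si](C)(C)C(C)(C)C)C([C@H](C)CCO[Si](c4ccccc4)(c4ccccc4)C(C)(C)C)=CC1
F6 | step 17 | acetonide allylic alcohol (C4–CH2OH) | OCC1=C2C[C@@H]3OC(C)(C)O[C@]3(C)[C@H]2[C@@H](O[Si](C)(C)C(C)(C)C)[C@@H]([C@H](C)CCO[Si](c4ccccc4)(c4ccccc4)C(C)(C)C)CC1
F7 | step 17 | 4-methylene acetonide, H-3a β | C=C1CC[C@H]([C@H](C)CCO[Si](c4ccccc4)(c4ccccc4)C(C)(C)C)[C@H](O[Si](C)(C)C(C)(C)C)[C@H]2[C@@H]1C[C@@H]3OC(C)(C)O[C@]23C
F8 | step 17 | 4-methylene 1β,2β-diol | C=C1CC[C@H]([C@H](C)CCO[Si](c4ccccc4)(c4ccccc4)C(C)(C)C)[C@H](O[Si](C)(C)C(C)(C)C)[C@H]2[C@@H]1C[C@H](O)[C@]2(C)O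
F9 | step 17 | 1β-hydroxy-2-ketone | C=C1CC[C@H]([C@H](C)CCO[Si](c4ccccc4)(c4ccccc4)C(C)(C)C)[C@H](O[Si](C)(C)C(C)(C)C)[C@H]2[C@@H]1CC(=O)[C@]2(C)O
F10 | step 17 | C2 trisylhydrazone | C=C1CC[C@H]([C@H](C)CCO[Si](c4ccccc4)(c4ccccc4)C(C)(C)C)[C@H](O[Si](C)(C)C(C)(C)C)[C@H]2[C@@H]1CC(=NNS(=O)(=O)c3c(C(C)C)cc(C(C)C)cc3C(C)C)[C@]2(C)O
F11 | step 19 | primary allylic methyl carbonate of 26 | COC(=O)OCC1=C2C=C[C@](C)(O)[C@H]2[C@@H](O[Si](C)(C)C(C)(C)C)[C@@H]([C@H](C)CCO[Si](c3ccccc3)(c3ccccc3)C(C)(C)C)CC1
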